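The readings were generated by integration on assumed constants; the scatter is artificial.

**Leftover L.** What you read here is the L left when the flask stops changing, because it says whether D or L ends ahead. L and Z join one to one to D over the catalyst Q, and G is Q tied up in pairs.

in all of them: L 1.5 M; Q 30 mM
- north-west: Z 1.1 M; run made earlier
- west: Z 1.8 M; run made earlier
- Friday's: Z 0.900 M; time 2.5 min
- Tuesday's: Z 1.40 M; time 2.5 min

| run | time / s | L / % | D / % |
|---|---|---|---|
| north-west | 10.0 | 63.0 | 36.3 |
| north-west | 20.0 | 55.5 | 44.1 |
| north-west | 50.0 | 54.1 | 46.4 |
| north-west | 120 | 54.4 | 46.5 |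
| west | 25.0 | 36.9 | 63.3 |
| west | 50.0 | 35.8 | 64.5 |
| west | 80.0 | 35.9 | 64.4 |
| west | 120 | 36.0 | 64.0 |

(scatter of a reading: 0.5 percentage points)

- which of these there is most of at the end, counted by the L in it, Friday's (D / L)
- which of these there is most of at the end, counted by the L in it, Tuesday's (D / L)
- amount of the one of these that there is most of at the end, in percent of the L charged, Friday's
- amount of the one of these that there is most of at the end, in percent of the L charged, Tuesday's

- reactions considered so far: L + Z + Q <-> D + Q; 2 Q <-> G

**Bench rule.** You would call Z the limiting reagent, since it is charged below L on both new flasks, and you would say that one Z takes one L, so anything above 0.5 equivalents puts D ahead. Friday's flask has 0.600 equivalents and Tuesday's 0.933, so the rule says D in both. But the north-west run had 0.733 equivalents and ended with L at 54.4% against D at 46.5%, so the border lies higher.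

**The border.** The north-west readings stop moving by 50.0 s, and the asked time is 3.00 times that, so I treat both new flasks as at rest. There K, meaning D divided by L and by free Z, is constant. The last north-west readings give 2.12 M⁻¹ and the last west readings 2.12 M⁻¹.

Where D equals L in a flask at rest, each holds half the L charged, here 0.750 M, and free Z must equal 1/K. So the crossing charge, the Z at which D draws level with L, is that amount plus 1/K, or 1.22 M. With L at 1.5 M, Friday's 0.900 M lies below it and Tuesday's 1.40 M above it, so I expect L ahead on Friday's and D ahead on Tuesday's.

**The forecast.** It gives L at 60.6% on Friday's (59.5% to 61.8%) and D at 54.8% on Tuesday's (53.7% to 55.9%), saying of the plateaus: "these look like true equilibria".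

**The flask.** Friday's ends with L at 60.3% and Tuesday's with D at 55.3%, both inside the forecast's ranges.

    L + Z + Q ⇌ D + Q, rate k1*[L]*[Z]*[Q] forward; the back reaction follows from the equilibrium constant (K = 2.17 M⁻¹, k = 3.74 M⁻² s⁻¹)
    2 Q ⇌ G, settled at all times (K = 11.0 M⁻¹)

Lowering Z in Tuesday's flask to 1.19 M moves its D by 6 points, and the crossing charge of 1.22 M stands between that amount and 1.40 M. For the neighbour with Friday's Z but 0.38 M of L, the crossing charge falls to 0.662 M, below its 0.900 M of Z, and there D ends ahead at 59.4%.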